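**Plan**

1. Numbering: 1,2-dioxane O1, O2, C3 (CH2CO2H), C4 (CH3), C5, C6 (CH3 and side chain C1'–C10' with methyls at C2' and C6'). The retrosynthesis first cuts C3–CH2CO2H (peroxycarbenium ion plus silyl ketene acetal), then puts a helper hydroxyl on C5, then cuts C4–C5 and O2–C3 together, leaving propanal and an α-peroxy aldehyde (C5, C6, O1, O2).
2. The α-peroxy aldehyde goes back to a 2,2-disubstituted epoxide (C6–O1 by perhydrolysis with inversion), then to a methyl ketone, and this to (R)-citronellyl bromide, a phenethyl Grignard reagent and pent-3-en-2-one.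
3. Forward: the chain is joined first (4 steps), then come epoxide, tertiary hydroperoxide and silyl-masked α-peroxy aldehyde; the only ring, the 1,2-dioxane, arises in step 9; the C5 hydroxyl is then removed and the acetic acid arm is put on C3 last.
4. The event is possible because C3–C4–C5 is an aldol array once C5 bears OH, because O2 and C3 are the ends of the six-atom chain O2–O1–C6–C5–C4–C3 so that the γ-hydroperoxy aldehyde closes to the six-membered peroxyacetal, and because quaternary C6 makes the aldehyde a pure acceptor.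
5. Stereochemistry: C6' from the chiral pool; C2' by catalytic asymmetric conjugate addition; C6 by asymmetric epoxidation followed by inversion; C4 by L-proline; C3 by axial attack on the peroxycarbenium ion under control of C4 and C6.

Key step: step 9

Assumption: the sense of induction written for the chiral catalysts of steps 4 and 5 is the expected one; if either proves opposite, the mirror-image ligand is used and nothing else changes.

**Route**

Step 1
Reactants: 1 (R)-citronellyl bromide [(6R)-8-bromo-2,6-dimethyloct-2-ene]; 2 2-phenylethylmagnesium chloride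
Product: 3 (6S)-2,6-dimethyl-10-phenyldec-2-ene
Conditions: Li2CuCl4 (3 mol %), THF, −10 °C to rt
Reagents that add atoms: none
Why: Copper-catalysed alkyl–alkyl cross-coupling of a primary bromide with a primary Grignard reagent; the methyl stereocentre (later C6') is bought with 1, is remote from the reacting carbon and is carried through unchanged (the descriptor changes from R to S only because the ranking of its two chains is reversed).

Step 2
Reactants: 3 (6S)-2,6-dimethyl-10-phenyldec-2-ene
Product: 5 (4S)-4-methyl-8-phenyloctan-1-ol, via (4S)-4-methyl-8-phenyloctanal 4 (not isolated)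
Conditions: O3, CH2Cl2/MeOH, −78 °C; then NaBH4, −78 °C to rt
Reagents that add atoms: ozone, O=[O+][O-]
Why: Ozonolysis of the trisubstituted alkene with reductive work-up should cleave the isopropylidene end to the primary alcohol while the arene and the stereocentre stay untouched.

Step 3
Reactants: 5 (4S)-4-methyl-8-phenyloctan-1-ol
Product: 6 [(5S)-8-bromo-5-methyloctyl]benzene
Conditions: CBr4, PPh3, CH2Cl2, 0 °C
Reagents that add atoms: carbon tetrabromide, BrC(Br)(Br)Br
Why: Appel bromination of an unhindered primary alcohol; no stereocentre is involved.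

Step 4
Reactants: 6 [(5S)-8-bromo-5-methyloctyl]benzene; 7 (E)-pent-3-en-2-one
Product: 9 (4R,8S)-4,8-dimethyl-12-phenyldodecan-2-one, via [(4S)-4-methyl-8-phenyloctyl]magnesium bromide 8 (not isolated)
Conditions: Mg, Et2O, reflux; then CuBr·SMe2 (5 mol %), (S)-1-[(R)-2-(diphenylphosphino)ferrocenyl]ethyldicyclohexylphosphine (6 mol %), tBuOMe, −75 °C; 1 M HCl
Reagents that add atoms: none
Why: Copper-catalysed asymmetric conjugate addition of a primary alkyl Grignard reagent to an acyclic enone; the new centre C4 of 9 (later C2', R) is set by the chiral ferrocenyl diphosphine catalyst, independently of the remote C8 centre.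

Step 5
Reactants: 9 (4R,8S)-4,8-dimethyl-12-phenyldodecan-2-one
Product: 10 (2S)-2-[(2R,6S)-2,6-dimethyl-10-phenyldecyl]-2-methyloxirane
Conditions: Me3S(O)I, NaH, THF, rt; then LaLi3[(S)-1,1'-bi-2-naphtholate]3 (5 mol %), [2,4,6-(MeO)3C6H2]3P=O (5 mol %), 5 Å MS, THF, rt
Reagents that add atoms: trimethylsulfoxonium iodide, C[S+](C)(C)=O.[I-]
Why: Catalytic asymmetric Corey–Chaykovsky epoxidation of a methyl ketone; the heterobimetallic binaphtholate catalyst tells methyl from the CH2 chain and sets the quaternary carbon (2S), which a substrate-based method could not do because the two carbon groups are sterically alike.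

Step 6
Reactants: 10 (2S)-2-[(2R,6S)-2,6-dimethyl-10-phenyldecyl]-2-methyloxirane
Product: 11 (2R,4R,8S)-2-hydroperoxy-2,4,8-trimethyl-12-phenyldodecan-1-ol
Conditions: anhydrous H2O2 in Et2O (10 equiv), H3PMo12O40 (2 mol %), rt
Reagents that add atoms: hydrogen peroxide, OO
Why: Acid-catalysed perhydrolysis (ring opening of the epoxide by H2O2 at the more substituted carbon), a known reaction of 2,2-disubstituted epoxides; the borderline SN2 opening should invert the quaternary centre and so turn the 2S epoxide into the 2R hydroperoxide that is C6 of the dioxane.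

Step 7
Reactants: 11 (2R,4R,8S)-2-hydroperoxy-2,4,8-trimethyl-12-phenyldodecan-1-ol
Product: 12 triethyl{[(2R,4R,8S)-2,4,8-trimethyl-12-phenyl-2-(triethylsilylperoxy)dodecyl]oxy}silane
Conditions: Et3SiCl (2.4 equiv), imidazole, DMF, 0 °C
Reagents that add atoms: chlorotriethylsilane, CC[Si](Cl)(CC)CC
Why: O-Silylation of both the hydroperoxide and the primary alcohol, which avoids any need to tell the two hydroxyl groups apart and masks the OOH for the next two steps.

Step 8
Reactants: 12 triethyl{[(2R,4R,8S)-2,4,8-trimethyl-12-phenyl-2-(triethylsilylperoxy)dodecyl]oxy}silane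
Product: 13 (2R,4R,8S)-2,4,8-trimethyl-12-phenyl-2-(triethylsilylperoxy)dodecanal
Conditions: (COCl)2, DMSO, CH2Cl2, −78 to −40 °C; Et3N, −78 to 0 °C
Reagents that add atoms: none
Why: Swern oxidation, which converts primary triethylsilyl ethers directly into aldehydes; the tertiary silyl peroxide carries no oxidisable C–H, and the aldehyde has no α-hydrogen, so the quaternary centre cannot epimerise (13 is used crude).

Step 9
Reactants: 13 (2R,4R,8S)-2,4,8-trimethyl-12-phenyl-2-(triethylsilylperoxy)dodecanal; 14 propanal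
Product: 17 (4S,5R,6R)-6-[(2R,6S)-2,6-dimethyl-10-phenyldecyl]-3-methoxy-4,6-dimethyl-1,2-dioxan-5-ol (both C3 anomers), via silylperoxy aldol 15 (not isolated), via 1,2-dioxane-3,5-diol 16 (not isolated)
Conditions: L-proline (20 mol %), DMF, 4 °C, slow addition of 14 (3 equiv); excess 14 removed in vacuo; then MeOH, CSA (0.5 equiv), 0 °C to rt
Reagents that add atoms: methanol, CO
Why: L-Proline and propanal give the (E)-enamine, which adds through the hydrogen-bonded chair transition state to the carbonyl of 13 (C4–C5 bond, enamine aldol); acidic methanol then removes Et3Si from O2, the freed hydroperoxide adds to the C3 aldehyde (O2–C3 bond) and hemiacetal 16 is converted into the methyl peroxyacetal 17. The closest known reactions are the proline-catalysed direct cross-aldol of propanal with α-branched or non-enolizable aldehydes and the ring closure of γ-hydroperoxy carbonyl compounds to 3-alkoxy-1,2-dioxanes in acidic alcohol. The one ring closed is the 1,2-dioxane (O1–O2–C3–C4–C5–C6), by 6-exo-trig addition of O2 to the C3 carbonyl. C4 (S) is set by the catalyst (enamine face fixed by the proline carboxylic acid) and so is the helper centre C5 (R, anti to the C4 methyl in the open chain); C3 forms as both anomers, which does not matter because C3 is ionized in step 12, and C6 is not touched. The step needs cross- over self-aldol selectivity, secured because 13 has a quaternary α-carbon and can only be the acceptor (activated by the α-peroxy oxygen) while 14 is added slowly; it also needs the hydroperoxide masked until the C5 carbonyl is consumed, since a free α-hydroperoxy aldehyde would fragment, and the silyl peroxide does this. C6 cannot relay its configuration to C4 because its methyl and CH2 groups are sterically alike, which is why C4 is put under catalyst control.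

Step 10
Reactants: 17 (4S,5R,6R)-6-[(2R,6S)-2,6-dimethyl-10-phenyldecyl]-3-methoxy-4,6-dimethyl-1,2-dioxan-5-ol
Product: 18 O-{(4S,5R,6R)-6-[(2R,6S)-2,6-dimethyl-10-phenyldecyl]-3-methoxy-4,6-dimethyl-1,2-dioxan-5-yl} O-phenyl carbonothioate
Conditions: PhOC(S)Cl, pyridine, DMAP (cat.), CH2Cl2, 0 °C to rt
Reagents that add atoms: O-phenyl chlorothionoformate, S=C(Cl)Oc1ccccc1
Why: Thioacylation of the secondary alcohol under neutral conditions gives the Barton–McCombie precursor without harm to the peroxyacetal.

Step 11
Reactants: 18 O-{(4S,5R,6R)-6-[(2R,6S)-2,6-dimethyl-10-phenyldecyl]-3-methoxy-4,6-dimethyl-1,2-dioxan-5-yl} O-phenyl carbonothioate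
Product: 19 (4S,6R)-6-[(2R,6S)-2,6-dimethyl-10-phenyldecyl]-3-methoxy-4,6-dimethyl-1,2-dioxane (both C3 anomers)
Conditions: Bu3SnH, AIBN (cat.), toluene, 80 °C
Reagents that add atoms: none
Why: Barton–McCombie deoxygenation removes the helper oxygen at C5; the C5 radical sits in the ring with the O1–O2 bond gauche to it (C5···O1–O2 angle near 90°), so the attack on oxygen that destroys open-chain β-peroxy radicals is geometrically blocked and hydrogen transfer from the tin hydride should win, in line with known tin hydride reductions of ring-substituted cyclic peroxides; C5 becomes CH2 and no stereocentre is formed.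

Step 12
Reactants: 19 (4S,6R)-6-[(2R,6S)-2,6-dimethyl-10-phenyldecyl]-3-methoxy-4,6-dimethyl-1,2-dioxane; 20 tert-butyl[(1-methoxyethenyl)oxy]dimethylsilane
Product: 21 methyl 2-{(3S,4S,6R)-6-[(2R,6S)-2,6-dimethyl-10-phenyldecyl]-4,6-dimethyl-1,2-dioxan-3-yl}acetate
Conditions: TMSOTf (20 mol %), CH2Cl2, −78 °C
Reagents that add atoms: none
Why: Lewis-acid-mediated substitution of the peroxyacetal through the cyclic peroxycarbenium ion (Mukaiyama-type addition of a silyl ketene acetal, known for 3-alkoxy-1,2-dioxanes); the ion should adopt the half-chair with the C4 methyl pseudoequatorial (the other half-chair would set it syn-axial to a C6 substituent) and be attacked axially on the face that leads to a chair, which places CH2CO2Me cis to the C4 methyl and gives 3S (the deoxygenation comes first because an axial C5 oxygen would shield this face).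

Step 13
Reactants: 21 methyl 2-{(3S,4S,6R)-6-[(2R,6S)-2,6-dimethyl-10-phenyldecyl]-4,6-dimethyl-1,2-dioxan-3-yl}acetate
Product: 22 2-{(3S,4S,6R)-6-[(2R,6S)-2,6-dimethyl-10-phenyldecyl]-4,6-dimethyl-1,2-dioxan-3-yl}acetic acid
Conditions: LiOH, THF/H2O, 0 °C; then 1 M HCl
Reagents that add atoms: lithium hydroxide, [Li+].[OH-]
Why: Saponification of the methyl ester, the usual last step for 1,2-dioxane-3-acetic acids; low temperature and short contact should keep retro-oxa-Michael opening at C3 from competing, so no stereocentre changes.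

**Compound list**

1 | (R)-citronellyl bromide, (6R)-8-bromo-2,6-dimethyloct-2-ene | C[C@@H](CCBr)CCC=C(C)C | starting material
2 | 2-phenylethylmagnesium chloride | Cl[Mg]CCc1ccccc1 | starting material
3 | (6S)-2,6-dimethyl-10-phenyldec-2-ene | C[C@@H](CCCCc1ccccc1)CCC=C(C)C | intermediate
4 | (4S)-4-methyl-8-phenyloctanal | C[C@@H](CCCCc1ccccc1)CCC=O | intermediate
5 | (4S)-4-methyl-8-phenyloctan-1-ol | C[C@@H](CCCCc1ccccc1)CCCO | intermediate
6 | [(5S)-8-bromo-5-methyloctyl]benzene | C[C@@H](CCCCc1ccccc1)CCCBr | intermediate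
7 | (E)-pent-3-en-2-one | C/C=C/C(C)=O | starting material
8 | [(4S)-4-methyl-8-phenyloctyl]magnesium bromide | C[C@@H](CCCCc1ccccc1)CCC[Mg]Br | intermediate
9 | (4R,8S)-4,8-dimethyl-12-phenyldodecan-2-one | C[C@@H](CCCCc1ccccc1)CCC[C@@H](C)CC(C)=O | intermediate
10 | (2S)-2-[(2R,6S)-2,6-dimethyl-10-phenyldecyl]-2-methyloxirane | C[C@@H](CCCCc1ccccc1)CCC[C@@H](C)C[C@@]1(C)CO1 | intermediate
11 | (2R,4R,8S)-2-hydroperoxy-2,4,8-trimethyl-12-phenyldodecan-1-ol | C[C@@H](CCCCc1ccccc1)CCC[C@@H](C)C[C@](OO)(C)CO | intermediate
12 | triethyl{[(2R,4R,8S)-2,4,8-trimethyl-12-phenyl-2-(triethylsilylperoxy)dodecyl]oxy}silane | C[C@@H](CCCCc1ccccc1)CCC[C@@H](C)C[C@](OO[Si](CC)(CC)CC)(C)CO[Si](CC)(CC)CC | intermediate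
13 | (2R,4R,8S)-2,4,8-trimethyl-12-phenyl-2-(triethylsilylperoxy)dodecanal | C[C@@H](CCCCc1ccccc1)CCC[C@@H](C)C[C@](OO[Si](CC)(CC)CC)(C)C=O | intermediate
14 | propanal | CCC=O | starting material
15 | (2S,3R,4R,6R,10S)-3-hydroxy-2,4,6,10-tetramethyl-14-phenyl-4-(triethylsilylperoxy)tetradecanal | C[C@@H](CCCCc1ccccc1)CCC[C@@H](C)C[C@](OO[Si](CC)(CC)CC)(C)[C@H](O)[C@H](C)C=O | intermediate
16 | (4S,5R,6R)-6-[(2R,6S)-2,6-dimethyl-10-phenyldecyl]-4,6-dimethyl-1,2-dioxane-3,5-diol, both C3 anomers | C[C@@H](CCCCc1ccccc1)CCC[C@@H](C)C[C@]1(C)[C@H](O)[C@H](C)C(O)OO1 | intermediate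
17 | (4S,5R,6R)-6-[(2R,6S)-2,6-dimethyl-10-phenyldecyl]-3-methoxy-4,6-dimethyl-1,2-dioxan-5-ol, both C3 anomers | C[C@@H](CCCCc1ccccc1)CCC[C@@H](C)C[C@]1(C)[C@H](O)[C@H](C)C(OC)OO1 | intermediate
18 | O-{(4S,5R,6R)-6-[(2R,6S)-2,6-dimethyl-10-phenyldecyl]-3-methoxy-4,6-dimethyl-1,2-dioxan-5-yl} O-phenyl carbonothioate, both C3 anomers | C[C@@H](CCCCc1ccccc1)CCC[C@@H](C)C[C@]1(C)[C@H](OC(=S)Oc2ccccc2)[C@H](C)C(OC)OO1 | intermediate
19 | (4S,6R)-6-[(2R,6S)-2,6-dimethyl-10-phenyldecyl]-3-methoxy-4,6-dimethyl-1,2-dioxane, both C3 anomers | C[C@@H](CCCCc1ccccc1)CCC[C@@H](C)C[C@]1(C)C[C@H](C)C(OC)OO1 | intermediate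
20 | tert-butyl[(1-methoxyethenyl)oxy]dimethylsilane | C=C(OC)O[Si](C)(C)C(C)(C)C | starting material
21 | methyl 2-{(3S,4S,6R)-6-[(2R,6S)-2,6-dimethyl-10-phenyldecyl]-4,6-dimethyl-1,2-dioxan-3-yl}acetate | C[C@@H](CCCCc1ccccc1)CCC[C@@H](C)C[C@]1(C)C[C@H](C)[C@H](CC(=O)OC)OO1 | intermediate
22 | 2-{(3S,4S,6R)-6-[(2R,6S)-2,6-dimethyl-10-phenyldecyl]-4,6-dimethyl-1,2-dioxan-3-yl}acetic acid | C[C@@H](CCCCc1ccccc1)CCC[C@@H](C)C[C@]1(C)C[C@H](C)[C@H](CC(=O)O)OO1 | target

**Count and risks**

Total steps: 13. Longest linear sequence: 13 steps (from 1).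

Steps most likely to fail:

Step 9. Addition of the enamine to the hindered, neopentyl-type carbonyl may be slower than self-aldolization of propanal, and the silyl group may be lost from the peroxide before the C5 carbonyl is consumed, which would open the way to fragmentation. The fallback sets out from 13: anti-crotylboration with (E)-crotyldiisopinocampheylborane of the hand that gives the 3R,4R alcohol (reagent control, ethanolamine work-up) should give the homoallylic alcohol (3R,4R,5R,7R,11S)-3,5,7,11-tetramethyl-15-phenyl-5-(triethylsilylperoxy)pentadec-1-en-4-ol F1. Ozonolysis of its terminal alkene (O3, CH2Cl2, −78 °C; Me2S) should give aldol 15, where the route is rejoined; 15 is then treated with CSA in MeOH as in step 9.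

Step 6. Opening of the tertiary epoxide carbon may gain carbocation character, so that the configuration at C6 is partly lost, or attack may stray to the primary carbon. The fallback sets out from 10: base-induced isomerization (LiNEt2, Et2O, reflux) to the 2-methylene alcohol (4R,8S)-4,8-dimethyl-2-methylidene-12-phenyldodecan-1-ol F2, silylation (Et3SiCl, imidazole) to its triethylsilyl ether triethyl{[(4R,8S)-4,8-dimethyl-2-methylidene-12-phenyldodecyl]oxy}silane F3, and Isayama–Mukaiyama hydroperoxysilylation (Co(acac)2, O2, Et3SiH, ClCH2CH2Cl, rt). This would give 12 together with its C2 epimer triethyl{[(2S,4R,8S)-2,4,8-trimethyl-12-phenyl-2-(triethylsilylperoxy)dodecyl]oxy}silane F4. The two are diastereomers and would be separated by preparative HPLC, and the route is rejoined at 12. This fallback trades control at C6 for a separation.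

Step 8. Chloride present under the Swern conditions may strip the silyl group from the peroxide, and the unmasked α-hydroperoxy aldehyde would then cleave between C5 and C6. The fallback sets out from 11: selective silylation of the more acidic hydroperoxide (TBSCl 1.05 equiv, imidazole, CH2Cl2, −20 °C) to (2R,4R,8S)-2-(tert-butyldimethylsilylperoxy)-2,4,8-trimethyl-12-phenyldodecan-1-ol F5, then buffered Dess–Martin oxidation of the free primary alcohol to (2R,4R,8S)-2-(tert-butyldimethylsilylperoxy)-2,4,8-trimethyl-12-phenyldodecanal F6. F6 takes the place of 13 in step 9 and should give the aldol (2S,3R,4R,6R,10S)-4-(tert-butyldimethylsilylperoxy)-3-hydroxy-2,4,6,10-tetramethyl-14-phenyltetradecanal F7 and, after the same acidic methanol stage, 17, where the route is rejoined.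

Further compounds
F1 | step 9 | (3R,4R,5R,7R,11S)-3,5,7,11-tetramethyl-15-phenyl-5-(triethylsilylperoxy)pentadec-1-en-4-ol | C[C@@H](CCCCc1ccccc1)CCC[C@@H](C)C[C@](OO[Si](CC)(CC)CC)(C)[C@H](O)[C@H](C)C=C
F2 | step 6 | (4R,8S)-4,8-dimethyl-2-methylidene-12-phenyldodecan-1-ol | C[C@@H](CCCCc1ccccc1)CCC[C@@H](C)CC(=C)CO
F3 | step 6 | triethyl{[(4R,8S)-4,8-dimethyl-2-methylidene-12-phenyldodecyl]oxy}silane | C[C@@H](CCCCc1ccccc1)CCC[C@@H](C)CC(=C)CO[Si](CC)(CC)CC
F4 | step 6 | triethyl{[(2S,4R,8S)-2,4,8-trimethyl-12-phenyl-2-(triethylsilylperoxy)dodecyl]oxy}silane | C[C@@H](CCCCc1ccccc1)CCC[C@@H](C)C[C@@](OO[Si](CC)(CC)CC)(C)CO[Si](CC)(CC)CC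
F5 | step 8 | (2R,4R,8S)-2-(tert-butyldimethylsilylperoxy)-2,4,8-trimethyl-12-phenyldodecan-1-ol | C[C@@H](CCCCc1ccccc1)CCC[C@@H](C)C[C@](OO[Si](C)(C)C(C)(C)C)(C)CO
F6 | step 8 | (2R,4R,8S)-2-(tert-butyldimethylsilylperoxy)-2,4,8-trimethyl-12-phenyldodecanal | C[C@@H](CCCCc1ccccc1)CCC[C@@H](C)C[C@](OO[Si](C)(C)C(C)(C)C)(C)C=O
F7 | step 8 | (2S,3R,4R,6R,10S)-4-(tert-butyldimethylsilylperoxy)-3-hydroxy-2,4,6,10-tetramethyl-14-phenyltetradecanal | C[C@@H](CCCCc1ccccc1)CCC[C@@H](C)C[C@](OO[Si](C)(C)C(C)(C)C)(C)[C@H](O)[C@H](C)C=O
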